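# Total synthesis proposal for CNP0348098.1 (compound 19)

## Analysis of the target

Numbering used throughout: ring A is the benzene ring, with C1 (CHO), C2 (chain C1'–C11'), C3 (chain C1''–C4'', extra methyl on C3''), C4–H, C5–H and C6 (OH).

- Target 19 is a salicylaldehyde with one carbocycle. Its four substituents stand side by side on ring A: OH on C6, CHO on C1, the (1'E,5'E)-3',4',10'-trihydroxyundecadienyl chain on C2, and the 2'',3''-dihydroxy-3''-methylbutyl chain on C3.
- The four stereocentres fall into three units that are too far apart to influence each other: C2'' (S), the threo glycol C3' (S)/C4' (S), and C10' (S).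
- The glycol lies between two E alkenes. C1'–C6' is therefore a hexa-1,5-diene-3,4-diol with local C2 symmetry, in the configuration that corresponds to L-tartaric acid.
- The sensitive groups are the free aldehyde and the doubly allylic glycol. C3' is also cinnamylic and prone to ionisation, allylic transposition and oxidation. The C2'' hydroxyl would close a six-membered ether onto C1' if C3' ionised.
- No single stereocentre is hard. The difficulty is the crowded contiguous array C6–C1–C2–C3, in which C2 is flanked on both sides. Classical arene chemistry installs these groups one at a time, with one halogenation and one coupling each.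
- The feature that invites the key step is the pair C2 (E-alkenyl) and C3 (CH2–CH(OH)–) next to the already substituted C1. This is the ipso/ortho pattern of a Catellani reaction. The C2'' hydroxyl, two atoms from ring A, marks an epoxide opened at its CH2 terminus by C3.
- Bonds C2–C1' and C3–C1'' can therefore be made in one operation from an aryl iodide that still carries hydrogen on C3.

## Retrosynthetic reasoning

**19 ⇒ 18.** No skeletal bond is cut. The aldehyde (dioxolane), the phenol (MOM ether), the glycol (acetonide) and the tertiary carbinol (TES ether) are all masked by groups that fall to dilute aqueous acid. Only one step then follows the key step. C10'–OH and C2''–OH stay free.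

**18 ⇒ 5 + 8 + 15 (key disconnection).** Two neighbouring bonds on ring A are cut together: C3–C1'' and C2–C1'.
- Cutting only C2–C1' would leave a tetrasubstituted aryl halide, which is the real problem of the target.
- Cutting both reduces ring A to the 1,2,3-trisubstituted iodide 5, with iodine on C2 and hydrogen on C3.
- The forward Catellani reaction must functionalise C3–H with the CH2 terminus of epoxide 8, then couple C2 with the terminal vinyl group of 15 as an E alkene.
- It joins three finished fragments and delivers the full carbon skeleton with all four stereocentres in place.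
- Because the three stereo-units do not communicate, bringing each in ready-made costs nothing in stereocontrol.

**15 ⇒ 11 + 14.** The C5'=C6' alkene is cut by cross metathesis. The cut exploits the local C2 symmetry. In 14 the two vinyl groups are homotopic, so mono-functionalisation can give only one compound. The forward reaction must stop after one metathesis and give the E alkene.

**14 ⇒ 12 (through 13).** Both vinyl groups are cut at C1'=C2' and at the carbon pair that later becomes C5'=C6'. The tartrate-derived diester 12 supplies C3' and C4' with the right threo configuration. The forward reaction is a double half-reduction and methylenation without isolation of the epimerisable dialdehyde 13.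

**11 ⇒ 9 + 10.** The C8'–C9' bond is cut. Epoxide 9 supplies C9'–C11' and the C10' stereocentre, and the Grignard reagent 10 supplies the rest. The forward opening must occur at the unsubstituted epoxide carbon, so C10' is never touched.

**8 ⇒ 7 ⇒ 6.** The two methyl–C3'' bonds are cut. Glycidic ester 6 supplies C1''–C3'' and the C2'' stereocentre. The forward double addition of a methyl nucleophile must be faster at the ester than at the epoxide. Silylation then blocks epoxide migration in the key step.

**5 ⇒ 4 ⇒ 2 ⇒ 1 (through 3).** The C1–CHO bond is cut. In 2 the position between iodine and the MOM ether is the most acidic and is addressed by chelation. Directed metalation to 3 followed by formylation therefore sets the 1,2,3-pattern. The acetal of 5 keeps the formyl group out of the palladium chemistry.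

## Alternatives that were turned down

**Alternative 1:** the textbook route, which cuts only C2–C1'.
- *Forward key step:* Heck reaction of the fully substituted aryl bromide A1 with 15 gives the prenylated styrene A2. A late Sharpless asymmetric dihydroxylation of the prenyl alkene follows.
- *Why turned down:* the arene problem is moved, not solved. A1 needs a regiocontrolled halogenation para to oxygen, a chemoselective coupling of one of two halogens, and a prenyl–metal coupling that is prone to α/γ scrambling.
- Each substituent costs its own step in the longest sequence.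
- The late dihydroxylation must then pick one of three alkenes in A2. C2'' is set only after the most valuable material has been assembled.

**Alternative 2:** setting C2'', C3' and C4' as a group, since all three have the facial sense of the same dihydroquinine-derived ligand.
- *Forward key step:* the precursor is the (E)-enediyne A3, assembled by two sp–sp2 couplings on a two-carbon linchpin. A double Sharpless asymmetric dihydroxylation gives the diynetetraol A4. A twofold hydroxyl-directed trans-hydroalumination follows.
- *Why turned down:* A3 still contains the prenylated tetrasubstituted ring A, so the hardest part remains.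
- An alkene flanked by two alkynes is electron-poor and flat, so it is the slowest and least well-differentiated olefin class for osmylation.
- The hydride step forces heavier masking of the aldehyde and adds redox steps after the key step. The sequence becomes clearly longer.

**Alternative 3:** building ring A itself by cutting C2–C3 and C1–C6.
- *Forward key step:* [4+2] cycloaddition of the 2-alkylfuran A5 with the enynal A6. Acid-induced opening of the oxygen bridge and loss of the C6 proton would then give the phenol.
- *Why turned down:* the frontier-orbital regiochemistry opposes the need. The unsubstituted furan terminus has the larger coefficient and pairs with the β-carbon of the ynal. The formyl-bearing carbon would thus end up next to the alkyl-bearing carbon.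
- Furan cycloadditions with disubstituted ynals are reversible and need Lewis acids.
- The aromatisation also needs acid. Neither fits the acetonide and the allylic oxygens of A6.

Key step: step 9

Assumption: potassium 5-norbornene-2-carboxylate (endo/exo mixture, from the commercial acid and KOH) is treated as a stock reagent; as mediator and base it leaves no atom in any product.

## Steps

Step 1
Reactants: 1 3-iodophenol
Product: 2 1-iodo-3-(methoxymethoxy)benzene
Conditions: MOMCl, i-Pr2NEt, CH2Cl2, 0 → 23 °C
Reagents that add atoms: chloromethyl methyl ether (MOMCl), COCCl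
Why: Simple O-alkylation of the phenol (MOM protection); the MOM ether is the directing group of step 2, survives base and palladium, and falls in the final acid step.

Step 2
Reactants: 2 1-iodo-3-(methoxymethoxy)benzene
Product: 4 2-iodo-6-(methoxymethoxy)benzaldehyde, via aryllithium 3 (not isolated)
Conditions: LiN(i-Pr)2 (1.1 equiv), THF, −78 °C; DMF, −78 → 0 °C; H2O
Reagents that add atoms: N,N-dimethylformamide (DMF), CN(C)C=O
Why: Directed ortho-metalation; the hydrogen between iodine and the MOM ether is the most acidic and is reached by chelation, and the amide base does not exchange the iodine as an alkyllithium would. Keeping 3 at −78 °C suppresses halogen migration and aryne formation before the formylation.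

Step 3
Reactants: 4 2-iodo-6-(methoxymethoxy)benzaldehyde
Product: 5 2-[2-iodo-6-(methoxymethoxy)phenyl]-1,3-dioxolane
Conditions: TMSOCH2CH2OTMS (1.5 equiv), TMSOTf (5 mol %), CH2Cl2, −78 → −20 °C; pyridine
Reagents that add atoms: 1,2-bis(trimethylsilyloxy)ethane, C[Si](C)(C)OCCO[Si](C)(C)C
Why: Noyori acetalisation under aprotic conditions, driven by formation of the Si–O–Si bond; catalytic silyl triflate at low temperature leaves the aryl MOM ether alone. The mask is needed because a free ortho-formyl group could trap the norbornylpalladium intermediate of step 9.

Step 4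
Reactants: 6 methyl (2S)-oxirane-2-carboxylate
Product: 7 2-[(2S)-oxiran-2-yl]propan-2-ol
Conditions: MeMgBr (2.1 equiv), Et2O–THF, −78 → −20 °C; Na2SO4·10H2O
Reagents that add atoms: methylmagnesium bromide, C[Mg]Br
Why: Double Grignard addition to the ester, which at low temperature is faster than epoxide opening. The stereocentre (future C2'') is not touched and keeps the descriptor S because the priority order of its substituents does not change.

Step 5
Reactants: 7 2-[(2S)-oxiran-2-yl]propan-2-ol
Product: 8 triethyl({2-[(2S)-oxiran-2-yl]propan-2-yl}oxy)silane
Conditions: TESOTf, 2,6-lutidine, CH2Cl2, −78 °C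
Reagents that add atoms: triethylsilyl trifluoromethanesulfonate (TESOTf), CC[Si](CC)(CC)OS(=O)(=O)C(F)(F)F
Why: Silylation of a tertiary alcohol with a silyl triflate and a hindered base, a standard operation on epoxy alcohols at low temperature. It blocks Payne rearrangement of the epoxy alcohol under the basic conditions of step 9 and makes the fragment less volatile.

Step 6
Reactants: 9 (2S)-2-methyloxirane ((S)-propylene oxide); 10 but-3-en-1-ylmagnesium bromide
Product: 11 (2S)-hept-6-en-2-ol
Conditions: CuI (10 mol %), THF, −30 → 0 °C; H2O
Reagents that add atoms: none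
Why: Copper-catalysed opening of a terminal epoxide by a Grignard reagent at the unsubstituted carbon. The C–O bond at the stereocentre stays intact, so C10' (S) comes unchanged from 9.

Step 7
Reactants: 12 dimethyl (4R,5R)-2,2-dimethyl-1,3-dioxolane-4,5-dicarboxylate
Product: 14 (4S,5S)-4,5-diethenyl-2,2-dimethyl-1,3-dioxolane, via dialdehyde 13 (not isolated)
Conditions: i-Bu2AlH (2.1 equiv), toluene, −78 °C; then Ph3P=CH2 [from Ph3PCH3Br, KN(SiMe3)2, THF], −78 → 23 °C; aq. potassium sodium tartrate
Reagents that add atoms: methyltriphenylphosphonium bromide, C[P+](c1ccccc1)(c1ccccc1)c1ccccc1.[Br-]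
Why: One-pot half-reduction and Wittig methylenation; 13 is released from its aluminium hemiacetal only in the presence of the ylide, so it is neither isolated nor epimerised. C3' and C4' come from the tartrate, and the change of descriptor from R to S reflects only the changed priorities.

Step 8
Reactants: 11 (2S)-hept-6-en-2-ol; 14 (4S,5S)-4,5-diethenyl-2,2-dimethyl-1,3-dioxolane
Product: 15 (2S,6E)-7-[(4S,5S)-5-ethenyl-2,2-dimethyl-1,3-dioxolan-4-yl]hept-6-en-2-ol
Conditions: second-generation Hoveyda–Grubbs catalyst (H2IMes)Cl2Ru=CH(C6H4-2-O-i-Pr) (3 mol %), 14 (3 equiv), CH2Cl2, 40 °C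
Reagents that add atoms: none
Why: Olefin cross metathesis of an unhindered terminal alkene with an allylically branched one, which favours the cross product and the E alkene. The two vinyl groups of 14 are homotopic, so mono-metathesis gives a single compound, and the excess of volatile 14 holds back the second metathesis.

Step 9
Reactants: 5 2-[2-iodo-6-(methoxymethoxy)phenyl]-1,3-dioxolane; 8 triethyl({2-[(2S)-oxiran-2-yl]propan-2-yl}oxy)silane; 15 (2S,6E)-7-[(4S,5S)-5-ethenyl-2,2-dimethyl-1,3-dioxolan-4-yl]hept-6-en-2-ol
Product: 18 (2S,6E)-7-[(4S,5S)-5-{(E)-2-[2-(1,3-dioxolan-2-yl)-6-{(2S)-2-hydroxy-3-methyl-3-[(triethylsilyl)oxy]butyl}-3-(methoxymethoxy)phenyl]ethenyl}-2,2-dimethyl-1,3-dioxolan-4-yl]hept-6-en-2-ol, via palladacycle 16 (not isolated), via arylpalladium iodide 17 (not isolated)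
Conditions: Pd(OAc)2 (10 mol %), XPhos (20 mol %), potassium 5-norbornene-2-carboxylate (1.5 equiv), 8 (3 equiv), 15 (1.5 equiv), NMP, 70 °C
Reagents that add atoms: none
Why: This is a Catellani reaction (palladium/norbornene cooperative catalysis) in its known variant with a terminal epoxide as ortho-alkylating agent and a Heck termination. Zerovalent palladium inserts into the C2–I bond of 5, the strained norbornene carboxylate inserts faster than the unactivated vinyl group of 15, and carboxylate-assisted metalation of the only free ortho position, C3–H, gives the five-membered divalent palladacycle 16. Palladacycle 16 attacks the unsubstituted CH2 of 8 in an SN2-type oxidative addition to tetravalent palladium, and aryl–alkyl reductive elimination forms C3–C1''; the C–O bond at C2'' is never broken, so its S configuration is carried over from 8. With both ortho positions filled, steric pressure drives β-carbon elimination of the norbornene and leaves arylpalladium iodide 17. Intermediate 17 adds to the terminal CH2 of the monosubstituted alkene of 15 (the 1,2-disubstituted C5'=C6' alkene is too hindered to insert), and syn insertion followed by syn β-hydride elimination of the benzylic hydrogen forms C2–C1' as the conjugated E alkene. No ring of the product is closed and no stereocentre is created: C2'', C3', C4' and C10' arrive in the fragments, and only the C1'=C2' geometry is set here. The step needs Heck termination to win over C–O reductive elimination of the pendant C2'' hydroxyl onto C2; the carboxylic acid released in the metalation keeps that hydroxyl protonated, and 15 is used in excess. The dioxolane on C1 supplies the ortho substituent that clean mono-alkylation requires, and because the new styrene is not a Michael acceptor the C2'' hydroxyl cannot add back to it.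

Step 10
Reactants: 18 (fully protected 19, name as in step 9)
Product: 19 3-[(2S)-2,3-dihydroxy-3-methylbutyl]-6-hydroxy-2-[(1E,3S,4S,5E,10S)-3,4,10-trihydroxyundeca-1,5-dien-1-yl]benzaldehyde
Conditions: 2 M aq. HCl, THF, 23 → 40 °C
Reagents that add atoms: water, O
Why: Acid hydrolysis of one silyl ether, two acetals and one ketal in a single operation; no C–O bond at a stereocentre is broken. The dioxolane falls first, and the liberated formyl group on C1, an acceptor ortho to the styrene, together with the neighbouring oxygen on C4', disfavours ionisation at C3' while the slower MOM and acetonide groups are cleaved.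

## Compound list

1 | 3-iodophenol | Oc1cccc(I)c1 | starting material
2 | 1-iodo-3-(methoxymethoxy)benzene | COCOc1cccc(I)c1 | intermediate
3 | [2-iodo-6-(methoxymethoxy)phenyl]lithium | COCOc1cccc(I)c1[Li] | intermediate
4 | 2-iodo-6-(methoxymethoxy)benzaldehyde | COCOc1cccc(I)c1C=O | intermediate
5 | 2-[2-iodo-6-(methoxymethoxy)phenyl]-1,3-dioxolane | COCOc1cccc(I)c1C1OCCO1 | intermediate
6 | methyl (2S)-oxirane-2-carboxylate | C1O[C@@H]1C(=O)OC | starting material
7 | 2-[(2S)-oxiran-2-yl]propan-2-ol | C1O[C@@H]1C(C)(C)O | intermediate
8 | triethyl({2-[(2S)-oxiran-2-yl]propan-2-yl}oxy)silane | C1O[C@@H]1C(C)(C)O[Si](CC)(CC)CC | intermediate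
9 | (2S)-2-methyloxirane | C[C@H]1CO1 | starting material
10 | but-3-en-1-ylmagnesium bromide | C=CCC[Mg]Br | starting material
11 | (2S)-hept-6-en-2-ol | C[C@H](O)CCCC=C | intermediate
12 | dimethyl (4R,5R)-2,2-dimethyl-1,3-dioxolane-4,5-dicarboxylate | COC(=O)[C@@H]1OC(C)(C)O[C@H]1C(=O)OC | starting material
13 | (4R,5R)-2,2-dimethyl-1,3-dioxolane-4,5-dicarbaldehyde | O=C[C@@H]1OC(C)(C)O[C@H]1C=O | intermediate
14 | (4S,5S)-4,5-diethenyl-2,2-dimethyl-1,3-dioxolane | C=C[C@@H]1OC(C)(C)O[C@H]1C=C | intermediate
15 | (2S,6E)-7-[(4S,5S)-5-ethenyl-2,2-dimethyl-1,3-dioxolan-4-yl]hept-6-en-2-ol | C[C@H](O)CCC/C=C/[C@@H]1OC(C)(C)O[C@H]1C=C | intermediate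
16 | aryl–norbornyl palladacycle (Pd bound to ring A C3 and to the exo norbornyl carbon, ring A C2 bound to the neighbouring exo carbon; phosphine omitted, carboxylate position and norbornyl configuration not specified), potassium salt | COCOc1ccc2[Pd]C3C4CC(C(C(=O)[O-])C4)C3c2c1C1OCCO1.[K+] | intermediate
17 | [2-(1,3-dioxolan-2-yl)-6-{(2S)-2-hydroxy-3-methyl-3-[(triethylsilyl)oxy]butyl}-3-(methoxymethoxy)phenyl]palladium iodide (phosphine omitted) | COCOc1ccc(C[C@H](O)C(C)(C)O[Si](CC)(CC)CC)c([Pd]I)c1C1OCCO1 | intermediate
18 | (2S,6E)-7-[(4S,5S)-5-{(E)-2-[2-(1,3-dioxolan-2-yl)-6-{(2S)-2-hydroxy-3-methyl-3-[(triethylsilyl)oxy]butyl}-3-(methoxymethoxy)phenyl]ethenyl}-2,2-dimethyl-1,3-dioxolan-4-yl]hept-6-en-2-ol | C[C@H](O)CCC/C=C/[C@@H]1OC(C)(C)O[C@H]1/C=C/c2c(C[C@H](O)C(C)(C)O[Si](CC)(CC)CC)ccc(OCOC)c2C3OCCO3 | intermediate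
19 | 3-[(2S)-2,3-dihydroxy-3-methylbutyl]-6-hydroxy-2-[(1E,3S,4S,5E,10S)-3,4,10-trihydroxyundeca-1,5-dien-1-yl]benzaldehyde | C[C@H](O)CCC/C=C/[C@H](O)[C@@H](O)/C=C/c1c(C[C@H](O)C(C)(C)O)ccc(O)c1C=O | target

## Step count and risk

Total step count: 10.

Longest linear sequence: 5 steps (steps 1, 2, 3, 9, 10). The epoxide branch (steps 4, 5) and the olefin branch (steps 6 or 7, then 8) each join at step 9.

**Step 9 (key step).**
- *Most likely failure:* leakage after the norbornene has left. The pendant C2'' hydroxyl can chelate palladium, and intramolecular C–O reductive elimination onto C2 can outrun insertion of an unactivated, allylically branched vinyl group. Such a group inserts more slowly than the acrylates usually used for termination.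
- *Second weakness:* the neopentyl-like surroundings of the epoxide CH2 can slow the oxidative addition. The palladacycle would then be consumed by a second molecule of aryl iodide.
- *Minor leak:* β-hydride elimination toward C3'.
- *Harmless event:* migration of the silyl group between the C3'' and C2'' oxygens, because step 10 removes it from either position.
- *Fallback:* the same three fragments are joined stepwise with a halogen placed on C3 beforehand. The fallback sets out from 5.
  - Bromination with NBS in MeCN, para to the MOM ether, should give 2-[3-bromo-2-iodo-6-(methoxymethoxy)phenyl]-1,3-dioxolane F1.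
  - A chemoselective Heck reaction of the weaker C–I bond with 15 (Pd(OAc)2, P(o-tol)3, Et3N, DMF, 80 °C) should give the bromostyrene F2.
  - t-BuLi (3.2 equiv, THF, −78 °C; one equivalent for the C10' hydroxyl) effects bromine–lithium exchange. BF3·OEt2-assisted opening of 8 at its CH2 terminus then returns to the route at 18.

**Step 8.**
- *Most likely failure:* the desymmetrisation is statistical. A second metathesis at the remaining vinyl group, self-metathesis of 11 and incomplete E selectivity can all erode the material balance. The first two follow from the similar reactivity of the two vinyl groups before and after the first event.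
- *Fallback:* the desymmetrisation is moved into the Heck termination. The fallback sets out from 14.
  - Diene 14 is used in large excess as the olefin partner with 5 and 8 under the conditions of step 9. This should give the terminal vinyl compound F3.
  - F3 has only one terminal alkene. Its cross metathesis with an excess of inexpensive 11, with the catalyst of step 8, is no longer statistical and returns to the route at 18.

**Step 10.**
- *Most likely failure:* the trans-fused acetonide and the aryl MOM ether need more acid than the other two groups. Prolonged exposure can cause ionisation at the cinnamylic C3', followed by allylic transposition or capture by the C2'' hydroxyl at C1'.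
- *Fallback:* the ketal is removed from the scheme before ring A is attached. The fallback sets out from 15.
  - Hydrolysis (2 M aq. HCl, THF), at a stage without a styrene, gives (3S,4S,5E,10S)-undeca-1,5-diene-3,4,10-triol F4.
  - TESCl and imidazole in DMF give the tris(triethylsilyl) ether F5.
  - F5 is used with 5 and 8 under the conditions of step 9 to give the tetrasilylated coupling product F6.
  - HF·pyridine in THF at 0 °C removes all silyl groups without acid strong enough for ionisation. A short treatment with 1 M aq. HCl in THF at 23 °C then cleaves the dioxolane and the MOM ether, returning to the route at 19.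

**Step 4.**
- *Most likely failure:* competing opening of the epoxide by bromide or by the Grignard reagent, and loss of the small, volatile, water-soluble product during isolation.
- *Fallback:* the tertiary carbinol is built after the arene union. The fallback sets out from 6.
  - Ester 6 serves as the epoxide partner of 5 and 15 under the conditions of step 9. Its CH2 terminus is unhindered and activated by the ester. This should give the α-hydroxy ester F7.
  - Excess MeMgBr (THF, −78 → 0 °C; two equivalents are consumed by the free hydroxyls) converts the ester into the tertiary carbinol and gives the diol F8.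
  - Diol F8 is the silyl-free analogue of 18. The conditions of step 10 return to the route at 19.

## Further compounds

F1 | step 9 | 2-[3-bromo-2-iodo-6-(methoxymethoxy)phenyl]-1,3-dioxolane | COCOc1ccc(Br)c(I)c1C1OCCO1
F2 | step 9 | (2S,6E)-7-[(4S,5S)-5-{(E)-2-[6-bromo-2-(1,3-dioxolan-2-yl)-3-(methoxymethoxy)phenyl]ethenyl}-2,2-dimethyl-1,3-dioxolan-4-yl]hept-6-en-2-ol | C[C@H](O)CCC/C=C/[C@@H]1OC(C)(C)O[C@H]1/C=C/c2c(Br)ccc(OCOC)c2C3OCCO3
F3 | step 8 | (2S)-1-[3-(1,3-dioxolan-2-yl)-2-{(E)-2-[(4S,5S)-5-ethenyl-2,2-dimethyl-1,3-dioxolan-4-yl]ethenyl}-4-(methoxymethoxy)phenyl]-3-methyl-3-[(triethylsilyl)oxy]butan-2-ol | C=C[C@@H]1OC(C)(C)O[C@H]1/C=C/c2c(C[C@H](O)C(C)(C)O[Si](CC)(CC)CC)ccc(OCOC)c2C3OCCO3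
F4 | step 10 | (3S,4S,5E,10S)-undeca-1,5-diene-3,4,10-triol | C[C@H](O)CCC/C=C/[C@H](O)[C@@H](O)C=C
F5 | step 10 | (3S,4S,5E,10S)-3,4,10-tris[(triethylsilyl)oxy]undeca-1,5-diene | C[C@H](O[Si](CC)(CC)CC)CCC/C=C/[C@H](O[Si](CC)(CC)CC)[C@@H](O[Si](CC)(CC)CC)C=C
F6 | step 10 | (2S)-1-[3-(1,3-dioxolan-2-yl)-4-(methoxymethoxy)-2-{(1E,3S,4S,5E,10S)-3,4,10-tris[(triethylsilyl)oxy]undeca-1,5-dien-1-yl}phenyl]-3-methyl-3-[(triethylsilyl)oxy]butan-2-ol | C[C@H](O[Si](CC)(CC)CC)CCC/C=C/[C@H](O[Si](CC)(CC)CC)[C@@H](O[Si](CC)(CC)CC)/C=C/c1c(C[C@H](O)C(C)(C)O[Si](CC)(CC)CC)ccc(OCOC)c1C1OCCO1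
F7 | step 4 | methyl (2S)-3-[3-(1,3-dioxolan-2-yl)-2-{(E)-2-[(4S,5S)-5-{(1E,6S)-6-hydroxyhept-1-en-1-yl}-2,2-dimethyl-1,3-dioxolan-4-yl]ethenyl}-4-(methoxymethoxy)phenyl]-2-hydroxypropanoate | C[C@H](O)CCC/C=C/[C@@H]1OC(C)(C)O[C@H]1/C=C/c2c(C[C@H](O)C(=O)OC)ccc(OCOC)c2C3OCCO3
F8 | step 4 | (2S)-1-[3-(1,3-dioxolan-2-yl)-2-{(E)-2-[(4S,5S)-5-{(1E,6S)-6-hydroxyhept-1-en-1-yl}-2,2-dimethyl-1,3-dioxolan-4-yl]ethenyl}-4-(methoxymethoxy)phenyl]-3-methylbutane-2,3-diol | C[C@H](O)CCC/C=C/[C@@H]1OC(C)(C)O[C@H]1/C=C/c2c(C[C@H](O)C(C)(C)O)ccc(OCOC)c2C3OCCO3
A1 | alternative 1 | 2-bromo-6-(methoxymethoxy)-3-(3-methylbut-2-en-1-yl)benzaldehyde | COCOc1ccc(CC=C(C)C)c(Br)c1C=O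
A2 | alternative 1 | 2-{(E)-2-[(4S,5S)-5-{(1E,6S)-6-hydroxyhept-1-en-1-yl}-2,2-dimethyl-1,3-dioxolan-4-yl]ethenyl}-6-(methoxymethoxy)-3-(3-methylbut-2-en-1-yl)benzaldehyde | C[C@H](O)CCC/C=C/[C@@H]1OC(C)(C)O[C@H]1/C=C/c2c(CC=C(C)C)ccc(OCOC)c2C=O
A3 | alternative 2 | (2S,8E)-11-[2-(1,3-dioxolan-2-yl)-3-(methoxymethoxy)-6-(3-methylbut-2-en-1-yl)phenyl]undec-8-ene-6,10-diyn-2-ol | C[C@H](O)CCCC#C/C=C/C#Cc1c(CC=C(C)C)ccc(OCOC)c1C1OCCO1
A4 | alternative 2 | (3S,4S,10S)-1-[6-{(2S)-2,3-dihydroxy-3-methylbutyl}-2-(1,3-dioxolan-2-yl)-3-(methoxymethoxy)phenyl]undeca-1,5-diyne-3,4,10-triol | C[C@H](O)CCCC#C[C@H](O)[C@@H](O)C#Cc1c(C[C@H](O)C(C)(C)O)ccc(OCOC)c1C1OCCO1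
A5 | alternative 3 | 2-(3-methylbut-2-en-1-yl)furan | CC(C)=CCc1ccco1
A6 | alternative 3 | (4E)-5-[(4S,5S)-5-{(1E,6S)-6-hydroxyhept-1-en-1-yl}-2,2-dimethyl-1,3-dioxolan-4-yl]pent-4-en-2-ynal | C[C@H](O)CCC/C=C/[C@@H]1OC(C)(C)O[C@H]1/C=C/C#CC=O
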